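**Retrosynthetic overview**
1. Structural feature: in the piperidine (primed atoms) C2' carries both N1' and ring-A carbon C6, and C6' lies four carbons further along; cutting N1'–C2' and N1'–C6' together reveals a 5-aryl-5-oxopentanoic acid (ketone carbon = C2', carboxyl carbon = C6').
2. This keto acid is condensed with (S)-phenylglycinol to a bicyclic lactam whose aminal carbon (the future C2') is fixed by the auxiliary; alane then replaces C–O by C–H with retention and reduces the lactam, and the auxiliary residue is exchanged for N-methyl.
3. Ring C (the pyranone) is cut at O1–C2 and at C3–C(=O)Ph to an ortho-hydroxyacetophenone and benzoyl chloride (Baker–Venkataraman logic). Only the ring-A oxygen para to C6 is carried as a silyl ether, so only that oxygen can become O1.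
4. The aryl–C2' bond comes from lithiation of the 3,5-dimethoxyphenol silyl ether between its methoxy groups and opening of glutaric anhydride.
5. Ring order: ring A is purchased; the piperidinone and oxazolidine rings form together (the oxazolidine is opened again in step 4); ring C is closed last and the two methyl ethers are removed at the end.

Key step: step 3

Remark: by the sequence rule C2' of the target is (R) (N1' > aryl C6 > C3' > H). The thermodynamic (3S,8aS) lactam and retentive hydride delivery together lead to this descriptor.

**Step 1**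
Reactants: 1 3,5-dimethoxyphenol
Product: 2 triisopropyl(3,5-dimethoxyphenoxy)silane
Conditions: TIPSCl, imidazole, DMF, rt
Reagents that add atoms: chlorotriisopropylsilane, CC(C)[Si](Cl)(C(C)C)C(C)C
Why: Silylation of a phenol with a silyl chloride and imidazole is routine, and the bulky silyl ether marks the oxygen that later becomes O1 while being a poor director for the metalation that follows.

**Step 2**
Reactants: 2 triisopropyl(3,5-dimethoxyphenoxy)silane; 3 glutaric anhydride
Product: 5 5-[2,6-dimethoxy-4-(triisopropylsilyloxy)phenyl]-5-oxopentanoic acid, via aryllithium 4 (not isolated)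
Conditions: n-BuLi, THF, 0 °C to rt; then cannulated into 3 (1.5 equiv), THF, −78 to 0 °C; 1 M HCl
Reagents that add atoms: none
Why: Directed ortho-metalation removes the proton flanked by the two methoxy groups (the hindered silyloxy group does not direct), and the aryllithium opens the cyclic anhydride to a lithium keto-carboxylate whose di-ortho-substituted ketone, together with inverse addition at low temperature, should suppress a second addition.

**Step 3**
Reactants: 5 5-[2,6-dimethoxy-4-(triisopropylsilyloxy)phenyl]-5-oxopentanoic acid; 6 (S)-2-amino-2-phenylethanol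
Product: 8 (3S,8aS)-8a-[2,6-dimethoxy-4-(triisopropylsilyloxy)phenyl]-3-phenylhexahydro-5H-[1,3]oxazolo[3,2-a]pyridin-5-one, via oxazolidine acid 7 (not isolated)
Conditions: pivalic acid (0.2 equiv), toluene, reflux, Dean–Stark, 24–48 h
Reagents that add atoms: none
Why: The primary amine condenses with the aryl ketone to an iminium ion, the hydroxyl adds to the iminium carbon to give oxazolidine 7 (5-endo-trig, the usual course of N,O-acetal formation), and the ring NH is then acylated by the tethered carboxylic acid with azeotropic loss of water to close the piperidinone (6-exo-trig). The closest known reaction type is the cyclocondensation of delta-oxo acids, aryl ketones included, with phenylglycinol to oxazolo[3,2-a]pyridin-5-ones. The only new stereocentre, the aminal carbon C8a, is set under thermodynamic control: 7 opens and closes reversibly through the iminium ion, so both epimers interconvert, and the equilibrium is drained toward the fused lactam in which the C8 methylene lies anti and the aryl group syn to the C3 phenyl, which is (3S,8aS) from the (S)-amino alcohol. The selectivity needed is therefore diastereoselectivity at C8a alone, and it is secured by the fixed C3 stereocentre together with equilibrating conditions (weak acid, reflux, water removal). The two ortho methoxy groups slow the first condensation, which is why an acid co-catalyst and prolonged water removal are specified; the silyl and methyl ethers are inert to these conditions.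

**Step 4**
Reactants: 8 (3S,8aS)-8a-[2,6-dimethoxy-4-(triisopropylsilyloxy)phenyl]-3-phenylhexahydro-5H-[1,3]oxazolo[3,2-a]pyridin-5-one
Product: 9 (2S)-2-[(2R)-2-[2,6-dimethoxy-4-(triisopropylsilyloxy)phenyl]piperidin-1-yl]-2-phenylethan-1-ol
Conditions: LiAlH4, AlCl3 (3:1, forms AlH3), THF, −78 °C to rt; Na2SO4·10H2O quench
Reagents that add atoms: none
Why: Alane reduces the lactam carbonyl to CH2 and, bound to the oxazolidine oxygen, ionises the C8a–O bond and delivers hydride to the same face (reductive oxazolidine opening with retention, the known behaviour of 8a-aryl lactams of this class), which turns (8aS) into (R)-C2'.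

**Step 5**
Reactants: 9 (2S)-2-[(2R)-2-[2,6-dimethoxy-4-(triisopropylsilyloxy)phenyl]piperidin-1-yl]-2-phenylethan-1-ol
Product: 11 (2R)-2-[2,6-dimethoxy-4-(triisopropylsilyloxy)phenyl]-1-methylpiperidine, via secondary amine 10 (not isolated)
Conditions: H2 (4 atm), Pd(OH)2/C, MeOH, rt; then 37% aq. CH2O, H2 (1 atm), rt
Reagents that add atoms: formaldehyde, C=O
Why: Catalytic hydrogenolysis should cleave the exocyclic benzylic C–N bond of the unhindered phenylethanol residue in preference to the ring C2'–N bond, which is shielded by two ortho methoxy groups, and the freed secondary amine is methylated in the same vessel by reductive amination, neither operation touching C2'.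

**Step 6**
Reactants: 11 (2R)-2-[2,6-dimethoxy-4-(triisopropylsilyloxy)phenyl]-1-methylpiperidine
Product: 12 3,5-dimethoxy-4-[(2R)-1-methylpiperidin-2-yl]phenol
Conditions: Bu4NF, AcOH (1.2 equiv each), THF, 0 °C to rt
Reagents that add atoms: none
Why: Fluoride-mediated cleavage of an aryl silyl ether is driven by the Si–F bond, and buffering with acetic acid leaves the methyl ethers and the amine untouched.

**Step 7**
Reactants: 12 3,5-dimethoxy-4-[(2R)-1-methylpiperidin-2-yl]phenol
Product: 13 1-{6-hydroxy-2,4-dimethoxy-3-[(2R)-1-methylpiperidin-2-yl]phenyl}ethan-1-one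
Conditions: Ac2O (3 equiv), BF3·OEt2 (4 equiv), CH2Cl2, 0 °C to rt; then K2CO3, MeOH/H2O, rt
Reagents that add atoms: acetic anhydride, CC(=O)OC(C)=O
Why: Boron trifluoride-promoted Friedel–Crafts acetylation (through the aryl acetate and a Fries-type shift) places the acetyl group ortho to the free hydroxyl, the two open ring positions being equivalent by symmetry, and the BF2 chelate formed with the phenol oxygen should stop the reaction at monoacylation.

**Step 8**
Reactants: 13 1-{6-hydroxy-2,4-dimethoxy-3-[(2R)-1-methylpiperidin-2-yl]phenyl}ethan-1-one; 14 benzoyl chloride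
Product: 16 5,7-dimethoxy-6-[(2R)-1-methylpiperidin-2-yl]-2-phenyl-4H-chromen-4-one, via diketone 15 (not isolated)
Conditions: LiN(SiMe3)2 (3.5 equiv), THF, −78 to −10 °C; 14, −78 °C to rt; aq. NH4Cl; then conc. HCl, AcOH, 40 °C
Reagents that add atoms: none
Why: Excess amide base forms the phenoxide–enolate dianion, which is C-benzoylated to the 1,3-diketone (one-pot variant of the Baker–Venkataraman sequence), and acid-catalysed cyclodehydration through the only free hydroxyl closes ring C with O1 para to C6.

**Step 9**
Reactants: 16 5,7-dimethoxy-6-[(2R)-1-methylpiperidin-2-yl]-2-phenyl-4H-chromen-4-one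
Product: 17 5,7-dihydroxy-6-[(2R)-1-methylpiperidin-2-yl]-2-phenyl-4H-chromen-4-one
Conditions: BBr3 (6 equiv), CH2Cl2, −78 to 0 °C; MeOH, then aq. NaHCO3 (pH 8), 0 °C
Reagents that add atoms: none
Why: Boron tribromide cleaves both aryl methyl ethers (Lewis acid complexation, then bromide attack at methyl), the 5-methoxy group assisted by chelation to C4=O, and the low temperature and cold bicarbonate quench are chosen so that the benzylic C2'–N bond does not ionise and C2' keeps its configuration.

**Compound list**
1 | 3,5-dimethoxyphenol | COc1cc(O)cc(OC)c1 | starting material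
2 | triisopropyl(3,5-dimethoxyphenoxy)silane | COc1cc(O[Si](C(C)C)(C(C)C)C(C)C)cc(OC)c1 | intermediate
3 | glutaric anhydride | O=C1CCCC(=O)O1 | starting material
4 | [2,6-dimethoxy-4-(triisopropylsilyloxy)phenyl]lithium | [Li]c1c(OC)cc(O[Si](C(C)C)(C(C)C)C(C)C)cc1OC | intermediate (not isolated)
5 | 5-[2,6-dimethoxy-4-(triisopropylsilyloxy)phenyl]-5-oxopentanoic acid | OC(=O)CCCC(=O)c1c(OC)cc(O[Si](C(C)C)(C(C)C)C(C)C)cc1OC | intermediate
6 | (S)-2-amino-2-phenylethanol | N[C@H](CO)c1ccccc1 | starting material
7 | 4-[(4S)-2-[2,6-dimethoxy-4-(triisopropylsilyloxy)phenyl]-4-phenyl-1,3-oxazolidin-2-yl]butanoic acid (C2 epimers in equilibrium) | OC(=O)CCCC1(c2c(OC)cc(O[Si](C(C)C)(C(C)C)C(C)C)cc2OC)N[C@@H](c2ccccc2)CO1 | intermediate (not isolated)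
8 | (3S,8aS)-8a-[2,6-dimethoxy-4-(triisopropylsilyloxy)phenyl]-3-phenylhexahydro-5H-[1,3]oxazolo[3,2-a]pyridin-5-one | O=C1CCC[C@@]2(c3c(OC)cc(O[Si](C(C)C)(C(C)C)C(C)C)cc3OC)OC[C@H](c3ccccc3)N12 | intermediate
9 | (2S)-2-[(2R)-2-[2,6-dimethoxy-4-(triisopropylsilyloxy)phenyl]piperidin-1-yl]-2-phenylethan-1-ol | OC[C@H](c1ccccc1)N1CCCC[C@@H]1c1c(OC)cc(O[Si](C(C)C)(C(C)C)C(C)C)cc1OC | intermediate
10 | (2R)-2-[2,6-dimethoxy-4-(triisopropylsilyloxy)phenyl]piperidine | N1CCCC[C@@H]1c1c(OC)cc(O[Si](C(C)C)(C(C)C)C(C)C)cc1OC | intermediate (not isolated)
11 | (2R)-2-[2,6-dimethoxy-4-(triisopropylsilyloxy)phenyl]-1-methylpiperidine | CN1CCCC[C@@H]1c1c(OC)cc(O[Si](C(C)C)(C(C)C)C(C)C)cc1OC | intermediate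
12 | 3,5-dimethoxy-4-[(2R)-1-methylpiperidin-2-yl]phenol | CN1CCCC[C@@H]1c1c(OC)cc(O)cc1OC | intermediate
13 | 1-{6-hydroxy-2,4-dimethoxy-3-[(2R)-1-methylpiperidin-2-yl]phenyl}ethan-1-one | CN1CCCC[C@@H]1c1c(OC)cc(O)c(C(C)=O)c1OC | intermediate
14 | benzoyl chloride | O=C(Cl)c1ccccc1 | starting material
15 | 1-{6-hydroxy-2,4-dimethoxy-3-[(2R)-1-methylpiperidin-2-yl]phenyl}-3-phenylpropane-1,3-dione | CN1CCCC[C@@H]1c1c(OC)cc(O)c(C(=O)CC(=O)c2ccccc2)c1OC | intermediate (not isolated)
16 | 5,7-dimethoxy-6-[(2R)-1-methylpiperidin-2-yl]-2-phenyl-4H-chromen-4-one | CN1CCCC[C@@H]1c1c(OC)cc2oc(-c3ccccc3)cc(=O)c2c1OC | intermediate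
17 | 5,7-dihydroxy-6-[(2R)-1-methylpiperidin-2-yl]-2-phenyl-4H-chromen-4-one | CN1CCCC[C@@H]1c1c(O)cc2oc(-c3ccccc3)cc(=O)c2c1O | target

**Step count**
Total: 9 steps. Longest linear sequence: 9 steps (1 to 17).

**Steps most likely to fail**

Step 3 (key step). Condensation at the di-ortho-substituted ketone may be slow or incomplete, so that open-chain amide formation or decomposition overtakes ring closure; equilibration at the aminal carbon may also be incomplete and leave a mixture of C8a epimers. The fallback sets out from silyl ether 2 (through aryllithium 4) and returns at secondary amine 10, bypassing steps 2–4. 5-Chloropentanal and (R)-2-methylpropane-2-sulfinamide are condensed (CuSO4, CH2Cl2) to the (R,E)-N-sulfinyl aldimine F1. Aryllithium 4 is transmetalated with MgBr2·OEt2 to the arylmagnesium bromide F2, which is added to F1 in toluene/CH2Cl2 at −48 °C. Delivery through the six-membered chelate of magnesium with the sulfinyl oxygen should give the (R)-configured sulfinamide F3, whose diastereomers are separable at this stage. KN(SiMe3)2 in THF then closes the ring by intramolecular N-alkylation to the N-sulfinylpiperidine F4. Brief treatment with HCl in MeOH at 0 °C removes the sulfinyl group to give 10, which is N-methylated as in the second operation of step 5. This replaces condensation at a hindered ketone by carbon–carbon bond formation at an unhindered aldimine.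

Step 5. Hydrogenolysis may stall at the crowded nitrogen, or the ring C2'–N bond, which is also benzylic, may be cleaved with ring opening. The fallback sets out from amino alcohol 9 and returns at 10. Pb(OAc)4 in CH2Cl2/MeOH at −10 °C cleaves the carbon–carbon bond of the 1,2-amino alcohol (glycol-type fragmentation). This expels formaldehyde and leaves the N-benzylidene iminium acetate F5. Immediate hydrolysis with cold dilute aqueous HCl releases 10 and benzaldehyde; 10 is then methylated with formaldehyde under the reductive conditions of step 5. No benzylic C–N hydrogenolysis is involved, so the ring bond is not at risk.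

Step 7. The boron Lewis acid may cleave the methyl ether flanked by the new acetyl group and the piperidine, which would free a second ortho hydroxyl and remove the regiochemical certainty of the later ring closure; alternatively the reaction may stop at O-acetylation because the complexed amine deactivates the ring. The fallback sets out from phenol 12 and returns at 13. A Houben–Hoesch acylation with acetonitrile, ZnCl2 and dry HCl (Et2O/MeCN, 0 °C) gives the aryl methyl ketimine F6, isolated as its hydrochloride. Hydrolysis in warm water then gives acetophenone 13. No ether-cleaving Lewis acid is present, and the nitrilium electrophile can only enter ortho to the free hydroxyl.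

**Further compounds**
F1 | step 3 | (R,E)-N-(5-chloropentylidene)-2-methylpropane-2-sulfinamide | CC(C)(C)[S@@](=O)/N=C/CCCCCl
F2 | step 3 | [2,6-dimethoxy-4-(triisopropylsilyloxy)phenyl]magnesium bromide | Br[Mg]c1c(OC)cc(O[Si](C(C)C)(C(C)C)C(C)C)cc1OC
F3 | step 3 | (R)-N-[(1R)-5-chloro-1-[2,6-dimethoxy-4-(triisopropylsilyloxy)phenyl]pentyl]-2-methylpropane-2-sulfinamide | CC(C)(C)[S@@](=O)N[C@H](CCCCCl)c1c(OC)cc(O[Si](C(C)C)(C(C)C)C(C)C)cc1OC
F4 | step 3 | (2R)-1-[(R)-tert-butylsulfinyl]-2-[2,6-dimethoxy-4-(triisopropylsilyloxy)phenyl]piperidine | CC(C)(C)[S@@](=O)N1CCCC[C@@H]1c1c(OC)cc(O[Si](C(C)C)(C(C)C)C(C)C)cc1OC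
F5 | step 5 | (2R)-1-benzylidene-2-[2,6-dimethoxy-4-(triisopropylsilyloxy)phenyl]piperidin-1-ium acetate | CC(=O)[O-].COc1cc(O[Si](C(C)C)(C(C)C)C(C)C)cc(OC)c1[C@H]1CCCC[N+]1=Cc1ccccc1
F6 | step 7 | 2-(1-iminoethyl)-3,5-dimethoxy-4-[(2R)-1-methylpiperidin-2-yl]phenol (ketimine, handled as hydrochloride) | CN1CCCC[C@@H]1c1c(OC)cc(O)c(C(C)=N)c1OC
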